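**Strategy**

The plan cuts the dihydrofuran ring (O1–C2–C3–C3a–C7a, benzofuran numbering) at C3–C3a and O1–C2. It exploits the enol unit C3a=C7a–O1 hidden in the six-membered ring. C3a is the only ring C–H carbon of an enantiopure 2-isobutyryl-4-methyl-4-prenylcyclohexane-1,3,5-trione, and O1 is the enol oxygen next to it on the acyl side. One palladium-catalysed operation unites this triketone with a five-carbon allylic carbonate/acetate: C-allylation at C3a, then O-closure at C2. This builds the ring and sets C2 under ligand control. The quaternary C5 comes from an enzymatically desymmetrised malonate. Enolate hydroxylation at C3a, then radical Markovnikov hydration of the isopropenyl group, complete the target.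

Key step: step 9

**Remarks on the chemistry (assumptions)**
- Tautomers: every enolised polycarbonyl compound is drawn as one tautomer, and CIP descriptors refer to that tautomer; the spatial arrangement at the quaternary carbon never changes.
- Enzyme: pig liver esterase is assumed to leave the (R)-half-ester, the sense expected for 2-methylmalonates whose second substituent is long; sense and ee must be checked on the half-ester.
- Ligand: the (S,S) ligand is written for the (2S) centre; both antipodes are sold, and the one that delivers (2S) is used.
- Order of the end game: C3a is oxidised before the alkene is hydrated, because a free C4 enol could bind or be oxidised by the hydration metal and could add to the neighbouring prenyl group; a mercury-based hydration is avoided for the same reason.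

**Route**

Step 1
Reactants: 1 dimethyl 2-methylmalonate; 2 1-bromo-3-methylbut-2-ene (prenyl bromide)
Product: 3 dimethyl 2-methyl-2-(3-methylbut-2-en-1-yl)malonate
Conditions: NaH (1.05 equiv), THF, 0 °C; then 2, 0 °C to rt
Reagents that add atoms: none
Why: Malonic ester alkylation (SN2), in which the sodium enolate of 1 has a single acidic C–H and the primary allylic bromide reacts at its CH2 end, so one C-alkylation gives the prochiral quaternary diester and no stereocentre arises.

Step 2
Reactants: 3 dimethyl 2-methyl-2-(3-methylbut-2-en-1-yl)malonate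
Product: 4 (R)-2-(methoxycarbonyl)-2,5-dimethylhex-4-enoic acid
Conditions: pig liver esterase, phosphate buffer (pH 7.5)/DMSO 9:1, 25 °C
Reagents that add atoms: water, O
Why: Enzymatic desymmetrisation (esterase hydrolysis of one of two enantiotopic ester groups), a known reaction of 2-alkyl-2-methylmalonates, sets the quaternary centre that becomes C5 and stops at the half-ester because the carboxylate is no longer a substrate.

Step 3
Reactants: 4 (R)-2-(methoxycarbonyl)-2,5-dimethylhex-4-enoic acid
Product: 5 methyl (S)-2-(chlorocarbonyl)-2,5-dimethylhex-4-enoate (same spatial arrangement, descriptor changes with priorities)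
Conditions: 1-chloro-N,N,2-trimethylprop-1-en-1-amine (1.1 equiv), CH2Cl2, 0 °C to rt; evaporate, use crude
Reagents that add atoms: 1-chloro-N,N,2-trimethylprop-1-en-1-amine, CC(C)=C(Cl)N(C)C
Why: Neutral acid chloride formation with an α-chloroenamine releases no free HCl, so the prenyl alkene and the methyl ester survive, and a centre without α-hydrogen can neither epimerise nor form a ketene.

Step 4
Reactants: 5 methyl (S)-2-(chlorocarbonyl)-2,5-dimethylhex-4-enoate; 6 5-methylhexane-2,4-dione
Product: 8 methyl (R)-2,8-dimethyl-2-(3-methylbut-2-en-1-yl)-3,5,7-trioxononanoate, via dilithium dienolate 7 (not isolated)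
Conditions: 6 (2.2 equiv), LiN(i-Pr)2 (4.4 equiv), THF, 0 °C; then 5, −78 to −20 °C; 1 M HCl
Reagents that add atoms: none
Why: γ-Acylation of a β-diketone dianion, in which the second deprotonation takes the methyl group rather than the isopropyl C–H, the terminal carbanion attacks the acid chloride in preference to the hindered ester, and the excess dianion absorbs the acidic proton of the product.

Step 5
Reactants: 8 methyl (R)-2,8-dimethyl-2-(3-methylbut-2-en-1-yl)-3,5,7-trioxononanoate
Product: 9 (R)-3-hydroxy-2-isobutyryl-6-methyl-6-(3-methylbut-2-en-1-yl)cyclohex-2-ene-1,5-dione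
Conditions: NaOMe (3 equiv), MeOH, reflux; then 1 M HCl
Reagents that add atoms: none
Why: Dieckmann (intramolecular Claisen) condensation, in which C6 of 8 attacks the ester in a six-ring closure helped by the quaternary carbon, the triketonate is the thermodynamic sink over O-acylation, and the acid-derived carbonyl ends beside the ring CH2 while the ester-derived one ends beside the acyl-bearing carbon, so the configuration is carried over.

Step 6
Reactants: 10 3-methylbut-2-en-1-ol (prenol)
Product: 11 methyl 3-methylbut-2-en-1-yl carbonate
Conditions: ClCO2Me (1.2 equiv), pyridine (1.5 equiv), CH2Cl2, 0 °C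
Reagents that add atoms: methyl chloroformate, COC(=O)Cl
Why: O-Acylation of a primary alcohol with a chloroformate places the better leaving group on the CH2 that is bound to the alkene CH.

Step 7
Reactants: 11 methyl 3-methylbut-2-en-1-yl carbonate
Product: 12 (E)-4-hydroxy-3-methylbut-2-en-1-yl methyl carbonate
Conditions: SeO2 (0.3 equiv), t-BuOOH (2.5 equiv), CH2Cl2, 0 °C to rt
Reagents that add atoms: tert-butyl hydroperoxide, CC(C)(C)OO (oxygen passed on through selenium dioxide, O=[Se]=O)
Why: Riley allylic oxidation (ene reaction, then [2,3]-sigmatropic shift) attacks the more substituted alkene end at the methyl group trans to the chain, which is the known way from prenyl esters to their (E)-allylic alcohols.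

Step 8
Reactants: 12 (E)-4-hydroxy-3-methylbut-2-en-1-yl methyl carbonate
Product: 13 (E)-4-[(methoxycarbonyl)oxy]-2-methylbut-2-en-1-yl acetate
Conditions: Ac2O (1.3 equiv), Et3N, DMAP (cat.), CH2Cl2, 0 °C to rt
Reagents that add atoms: acetic anhydride, CC(=O)OC(C)=O
Why: Acetylation of the primary allylic alcohol completes a bis-electrophile with two leaving groups of clearly different ionisation rate.

Step 9
Reactants: 9 (R)-3-hydroxy-2-isobutyryl-6-methyl-6-(3-methylbut-2-en-1-yl)cyclohex-2-ene-1,5-dione; 13 (E)-4-[(methoxycarbonyl)oxy]-2-methylbut-2-en-1-yl acetate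
Product: 15 (2S,5R)-4-hydroxy-7-isobutyryl-5-methyl-5-(3-methylbut-2-en-1-yl)-2-(prop-1-en-2-yl)-2,3-dihydrobenzofuran-6(5H)-one, via allylic acetate 14 (not isolated)
Conditions: Pd2(dba)3·CHCl3 (2.5 mol %), (1S,2S)-N,N'-bis[2-(diphenylphosphino)benzoyl]cyclohexane-1,2-diamine [(S,S)-DACH-phenyl ligand, 7.5 mol %], DBU (2.2 equiv), n-Bu4NCl (0.3 equiv), CH2Cl2, 0 °C to rt, 13 added over several hours; pH 4 work-up
Reagents that add atoms: none
Why: Zerovalent palladium ionises the methyl carbonate of 13 well before the acetate, and the enolate of 9 attacks the unsubstituted allyl terminus through its only ring C–H carbon (the future C3a), which forms C3–C3a and gives 14 (Tsuji–Trost allylation). Ionisation of the acetate in 14 then gives a 2-methyl-π-allylpalladium complex, which the oxygen on the future C7a captures at the internal terminus in a 5-exo closure (the 7-endo mode at the CH2 terminus is slower); this forms O1–C2 and leaves the isopropenyl group. The closest known reaction types are the palladium-catalysed [3+2] annulation of cyclic 1,3-diketones with but-2-ene-1,4-diyl diesters to 2-vinyl-2,3-dihydrofurans and the ligand-controlled cyclisation of phenols to 2-isopropenyl-2,3-dihydrobenzofurans. C2 is set by the chiral ligand: the two diastereomeric π-allyl complexes swap faces by π–σ–π through the CH2 terminus (chloride speeds this up), so both alkene isomers of 14 and both ionisation faces should drain through the faster-closing complex, while the remote C5 centre has little influence. The selectivity needed is closure through the C7a oxygen and not through the free vinylogous-acid oxygen beside C5; in the mono-anion the C7a oxygen is locked in the hydrogen-bond chelate to the isobutyryl carbonyl and would lose, so two equivalents of DBU remove that proton, after which this oxygen is the only one that belongs to both enolate systems of the substrate (β-triketonate and vinylogous carboxylate) and carries the most charge. The same base keeps 15 as its enolate, a poor leaving group, so that the allylic C2–O1 bond is not ionised again and C2 is not scrambled; slow addition of 13 holds back a second allylation at C3a.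

Step 10
Reactants: 15 (2S,5R)-4-hydroxy-7-isobutyryl-5-methyl-5-(3-methylbut-2-en-1-yl)-2-(prop-1-en-2-yl)-2,3-dihydrobenzofuran-6(5H)-one
Product: 16 (2S,3aR,5S)-3a-hydroxy-7-isobutyryl-5-methyl-5-(3-methylbut-2-en-1-yl)-2-(prop-1-en-2-yl)-3,3a-dihydrobenzofuran-4,6(2H,5H)-dione
Conditions: 2-(phenylsulfonyl)-3-phenyloxaziridine (1.5 equiv), KOt-Bu (0.2 equiv), THF, −20 °C to rt
Reagents that add atoms: 2-(phenylsulfonyl)-3-phenyloxaziridine, O=S(=O)(c1ccccc1)N1OC1c1ccccc1
Why: Davis oxidation (enolate hydroxylation), in which the potassium enolate of 15 attacks the oxaziridine oxygen through C3a (C7 is blocked by the acyl group and isolated alkenes do not react), the base turns over because 15 is far more acidic than the tertiary alcohol formed, and the reagent should approach anti to the C2 isopropenyl group, since C5 puts one carbon on each face (methyl on the isopropenyl face, prenyl CH2 on the other), which gives (3aR).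

Step 11
Reactants: 16 (2S,3aR,5S)-3a-hydroxy-7-isobutyryl-5-methyl-5-(3-methylbut-2-en-1-yl)-2-(prop-1-en-2-yl)-3,3a-dihydrobenzofuran-4,6(2H,5H)-dione
Product: 18 (2S,3aR,5S)-3a-hydroxy-2-(2-hydroxypropan-2-yl)-7-isobutyryl-5-methyl-5-(3-methylbut-2-en-1-yl)-3,3a-dihydrobenzofuran-4,6(2H,5H)-dione, via tertiary hydroperoxide 17 (not isolated)
Conditions: Co(acac)2 (20 mol %), PhSiH3 (1.5 equiv), O2 (1 atm), THF, 0 °C to rt, stopped when 16 is consumed; then PPh3
Reagents that add atoms: dioxygen, O=O
Why: Mukaiyama hydration (hydrogen-atom transfer from a cobalt hydride, O2 capture of the tertiary radical, reduction of the peroxide) should favour the open 1,1-disubstituted alkene over the trisubstituted prenyl alkene, whose CH end lies next to the quaternary C5, the allylic oxygen does not slow a radical addition as it would an ionic one, and no stereocentre is formed or touched.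

**Compound list**

1 | dimethyl 2-methylmalonate | COC(=O)C(C)C(=O)OC | starting material
2 | 1-bromo-3-methylbut-2-ene | CC(C)=CCBr | starting material
3 | dimethyl 2-methyl-2-(3-methylbut-2-en-1-yl)malonate | CC(C)=CCC(C)(C(=O)OC)C(=O)OC | intermediate
4 | (R)-2-(methoxycarbonyl)-2,5-dimethylhex-4-enoic acid | CC(C)=CC[C@@](C(=O)O)(C)C(=O)OC | intermediate
5 | methyl (S)-2-(chlorocarbonyl)-2,5-dimethylhex-4-enoate | CC(C)=CC[C@@](C(=O)Cl)(C)C(=O)OC | intermediate
6 | 5-methylhexane-2,4-dione | CC(C)C(=O)CC(C)=O | starting material
7 | dilithium dienolate of 5-methylhexane-2,4-dione (C1,C3-dianion) | [Li+].[Li+].C=C([O-])C=C([O-])C(C)C | intermediate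
8 | methyl (R)-2,8-dimethyl-2-(3-methylbut-2-en-1-yl)-3,5,7-trioxononanoate | CC(C)=CC[C@@](C(=O)CC(=O)CC(=O)C(C)C)(C)C(=O)OC | intermediate
9 | (R)-3-hydroxy-2-isobutyryl-6-methyl-6-(3-methylbut-2-en-1-yl)cyclohex-2-ene-1,5-dione | CC(C)=CC[C@@]1(C)C(=O)C(C(=O)C(C)C)=C(O)CC1=O | intermediate
10 | 3-methylbut-2-en-1-ol | CC(C)=CCO | starting material
11 | methyl 3-methylbut-2-en-1-yl carbonate | COC(=O)OCC=C(C)C | intermediate
12 | (E)-4-hydroxy-3-methylbut-2-en-1-yl methyl carbonate | COC(=O)OC/C=C(C)/CO | intermediate
13 | (E)-4-[(methoxycarbonyl)oxy]-2-methylbut-2-en-1-yl acetate | CC(=O)OC/C(C)=C/COC(=O)OC | intermediate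
14 | (E)-4-[(3R)-2,6-dihydroxy-5-isobutyryl-3-methyl-3-(3-methylbut-2-en-1-yl)-4-oxocyclohexa-1,5-dien-1-yl]-2-methylbut-2-en-1-yl acetate (drawn as the E isomer) | CC(C)=CC[C@@]1(C)C(=O)C(C(=O)C(C)C)=C(O)C(C/C=C(C)/COC(C)=O)=C1O | intermediate
15 | (2S,5R)-4-hydroxy-7-isobutyryl-5-methyl-5-(3-methylbut-2-en-1-yl)-2-(prop-1-en-2-yl)-2,3-dihydrobenzofuran-6(5H)-one | CC(C)=CC[C@@]1(C)C(=O)C(C(=O)C(C)C)=C2O[C@H](C(C)=C)CC2=C1O | intermediate
16 | (2S,3aR,5S)-3a-hydroxy-7-isobutyryl-5-methyl-5-(3-methylbut-2-en-1-yl)-2-(prop-1-en-2-yl)-3,3a-dihydrobenzofuran-4,6(2H,5H)-dione | CC(C)=CC[C@@]1(C)C(=O)C(C(=O)C(C)C)=C2O[C@H](C(C)=C)C[C@]2(O)C1=O | intermediate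
17 | (2S,3aR,5S)-2-(2-hydroperoxypropan-2-yl)-3a-hydroxy-7-isobutyryl-5-methyl-5-(3-methylbut-2-en-1-yl)-3,3a-dihydrobenzofuran-4,6(2H,5H)-dione | CC(C)=CC[C@@]1(C)C(=O)C(C(=O)C(C)C)=C2O[C@H](C(C)(C)OO)C[C@]2(O)C1=O | intermediate
18 | (2S,3aR,5S)-3a-hydroxy-2-(2-hydroxypropan-2-yl)-7-isobutyryl-5-methyl-5-(3-methylbut-2-en-1-yl)-3,3a-dihydrobenzofuran-4,6(2H,5H)-dione | CC(C)=CC[C@@]1(C)C(=O)C(C(=O)C(C)C)=C2O[C@H](C(C)(C)O)C[C@]2(O)C1=O | target

**Step count**

Total step count: 11. Longest linear sequence: 8 (steps 1–5 and 9–11). The electrophile 13 is made in 3 steps (6–8) on a side branch.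

**Three steps most likely to fail**

1. Step 9.
   - What may go wrong: ring closure may run through the enol oxygen beside the quaternary carbon. A second intermolecular allylation at C3a may overtake ionisation of the acetate. Face exchange of the π-allyl complex may be incomplete, which would weaken ligand control at C2.
   - Fallback (sets out from 9 and 13, comes back at 15): the two bond formations are separated and the rival oxygen is blocked in between. With Pd(PPh3)4 in THF at 0 °C and no added base only the carbonate should react, and 14 is isolated. Its free, non-chelated enol is the very oxygen responsible for a wrong closure. It is capped with MOMCl/i-Pr2NEt to give the methoxymethyl enol ether of 14 F1. Only the chelated enol oxygen is then left. Treatment with Pd2(dba)3·CHCl3, the chiral ligand and DBU (1.1 equiv) should close the ring to the 4-O-methoxymethyl ether of 15 F2. PPTS in MeOH at rt removes the acetal and returns 15.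

2. Step 10.
   - What may go wrong: facial selectivity may be poor, because the face to be attacked carries the prenyl chain of C5. Oxygen transfer to a strongly stabilised enolate may also be sluggish.
   - Fallback (sets out from 15, comes back at 16): the C3a–O bond is made as an ester with a larger and more electrophilic oxygen source. The sodium enolate of 15 (NaH, THF, 0 °C) is treated with dibenzoyl peroxide (SN2 at the peroxide oxygen, a known benzoyloxylation of 1,3-dicarbonyl enolates that leaves alkenes alone). This should give the C3a benzoate of 16 F3, on which C3a epimers can be separated. Mild methanolysis (K2CO3, MeOH, 0 °C) of the activated α-keto benzoate returns 16.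

3. Step 2.
   - What may go wrong: the enzyme may discriminate poorly between the two ester groups, since a five-carbon branched side chain lies near the chain length where the enzyme changes its preference. It may also select in the opposite sense. A small residue of the wrong enantiomer would be purged later, because after step 9 it is a diastereomer of 15.
   - Fallback (sets out from 3, comes back at 4): classical resolution replaces the enzyme. KOH (1 equiv) in MeOH gives the racemic half-ester F4. Crystallisation with 1-phenylethylamine gives the 1-phenylethylammonium salt of 4 F5; the amine enantiomer used is the one that gives the less soluble salt with the (R)-acid. Dilute KHSO4 releases 4. The acid left in the mother liquor is re-esterified (MeI, K2CO3) to the achiral diester 3 and recycled.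

**Further compounds**

F1 | step 9 | (E)-4-[(3R)-6-hydroxy-5-isobutyryl-2-(methoxymethoxy)-3-methyl-3-(3-methylbut-2-en-1-yl)-4-oxocyclohexa-1,5-dien-1-yl]-2-methylbut-2-en-1-yl acetate (methoxymethyl enol ether of 14) | CC(C)=CC[C@@]1(C)C(=O)C(C(=O)C(C)C)=C(O)C(C/C=C(C)/COC(C)=O)=C1OCOC
F2 | step 9 | (2S,5R)-7-isobutyryl-4-(methoxymethoxy)-5-methyl-5-(3-methylbut-2-en-1-yl)-2-(prop-1-en-2-yl)-2,3-dihydrobenzofuran-6(5H)-one (4-O-methoxymethyl ether of 15) | CC(C)=CC[C@@]1(C)C(=O)C(C(=O)C(C)C)=C2O[C@H](C(C)=C)CC2=C1OCOC
F3 | step 10 | (2S,3aR,5S)-7-isobutyryl-5-methyl-5-(3-methylbut-2-en-1-yl)-4,6-dioxo-2-(prop-1-en-2-yl)-2,3,5,6-tetrahydrobenzofuran-3a(4H)-yl benzoate (C3a benzoate of 16) | CC(C)=CC[C@@]1(C)C(=O)C(C(=O)C(C)C)=C2O[C@H](C(C)=C)C[C@]2(OC(=O)c3ccccc3)C1=O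
F4 | step 2 | racemic 2-(methoxycarbonyl)-2,5-dimethylhex-4-enoic acid (racemic half-ester) | CC(C)=CCC(C)(C(=O)O)C(=O)OC
F5 | step 2 | 1-phenylethylammonium (R)-2-(methoxycarbonyl)-2,5-dimethylhex-4-enoate (one amine enantiomer, its stereocentre left unspecified in the SMILES) | CC(C)=CC[C@@](C(=O)[O-])(C)C(=O)OC.CC([NH3+])c1ccccc1
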